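Readings and results are simulated from invented constants, and the scatter is random.

Per minute was my unit: the share of the free monomer present that entered chains each minute, a pseudo-first-order uptake rate. I assumed that each growing chain took up monomer equally in the flasks compared, and the feed gave them equal volumes at equal times, so this rate counted growing chains.

in all of them: pre-initiator 0.11 mM; stray impurity 12 µM
- Tuesday's: free monomer 5.1 mM (fed, over 4.0 min); protic impurity 10 mM; run made earlier; the fed solution adds 1.0 times the starting volume
- Thursday's: free monomer 21 mM (fed, over 4.0 min); protic impurity 10 mM; run made earlier; the fed solution adds 1.0 times the starting volume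
- gamma: free monomer 10 mM (fed, over 4.0 min); protic impurity 10.0 mM; the fed solution adds 1.0 times the starting volume; time 5.0 min
- theta: free monomer 30 mM (fed, over 4.0 min); protic impurity 10.0 mM; the fed solution adds 1.0 times the starting volume; time 5.0 min

| run | time / min | monomer in chains / % | free monomer / % |
|---|---|---|---|
| Tuesday's | 0.200 | 0 | 4 |
| Tuesday's | 0.417 | 0 | 8 |
| Tuesday's | 0.667 | 0 | 13 |
| Tuesday's | 1.33 | 5 | 26 |
| Tuesday's | 2.50 | 31 | 23 |
| Thursday's | 0.200 | 0 | 4 |
| Thursday's | 0.667 | 0 | 13 |
| Thursday's | 1.33 | 11 | 17 |
| Thursday's | 2.00 | 30 | 8 |
| Thursday's | 2.50 | 44 | 11 |

(scatter of a reading: 1.5 percentage points)

- amounts are per litre of the starting volume; all of the dose is in the solution fed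
- the average divides the monomer in chains by the number of chains begun, living and dead together
- the numbers in the tables scatter with a standard deviation of 1.5 percentage points
- the earlier runs do not show the number of chains; that part of a forecast is a guess
- percentages count the whole charge, also what has not yet gone in

* which of the two ends with the longer chains by the average number of monomer units in a chain (chains begun, living or dead) ("neither" if they lie within 10%) (gamma / theta / neither)
* average number of monomer units in a chain (chains begun, living or dead) at the end, gamma
* average number of monomer units in a chain (chains begun, living or dead) at the end, theta

I replaced the free monomer curve between 1.33 min and 2.50 min by the mean of its end readings, and divided the gain in chains by that mean and the time. Tuesday's run read 0.907 min⁻¹ and Thursday's 2.01 min⁻¹. Taking in Thursday's reading at 2.00 min moved the rate to 2.51 min⁻¹, but that free monomer reading of 8% lay 2.00 standard deviations below the one at 2.50 min, so I took this shift as a mark of the scatter and not as the cost of the mean.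

The charge rose by a factor 4.12, but the rate by 2.22, less than the charge. The logarithm of the second factor over that of the first gave a reading of 0.564, the chain exponent: I took chains to go as the charge to this power. Length is monomer in chains over chains begun, so at equal shares in chains it went as the charge to one minus the exponent. From gamma to theta that gave a factor 1.61, or 1.36 with the rate through the low reading. Both exceeded the margin, so I chose theta. The runs show no chain count, so I gave no absolute lengths.

The forecast said theta, “Theta ends longer”, with 125 (60 to 220) for gamma and 280 (130 to 450) for theta.

The simulation gave theta, with 240 for gamma and 496 for theta.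

    free monomer + initiator → living end + monomer in chains (k = 2.20 L mol⁻¹ s⁻¹)
    free monomer + living end → monomer in chains + living end, rate k2*[living end]*[free monomer] (k = 2000 L mol⁻¹ s⁻¹)
    pre-initiator → initiator (k = 0.0200 s⁻¹)
    protic impurity + free monomer → quenched substrate (k = 0.610 L mol⁻¹ s⁻¹)
    initiator + stray impurity → spent initiator (k = 38000 L mol⁻¹ s⁻¹)

With the simulated shares in chains, 84.1% for gamma and 90.6% for theta, the chain exponent gave theta a factor 1.73 over gamma, while the simulation gave 2.07. The neighbouring flask was theta's with 18 mM of free monomer, and it put 88.1% into chains. Starting from gamma's length, I raised the charge factor 1.80 to one minus the exponent and multiplied by the ratio of shares, which gave 325. The neighbouring flask ended at 352.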